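The route rests on cutting the C4–C5 and C9–C10 bonds of the trans-decalin, so that rings A and B come from one open C20 chain of polyprenoid geometry that already carries the side chain. Two features are exploited: the C3 oxygen beside the oxidized C18 on C4 marks a Sharpless 2,3-epoxy alcohol, and the exocyclic C8=C17 methylene beside C9 marks an allylsilane. In one operation a Lewis acid opens the epoxide, closes ring A and ring B and sets C4, C5, C9 and C10. The precursor is a (2S,3S)-epoxy triene with a silyloxymethyl group on the oxirane and a CH2SiMe3 group on C8, assembled by two successive couplings on a 1,1-dibromoalkene.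

Key step: step 13

Remark: atom numbers are labdane numbers (C18 = 4α carbon substituent, C19 = 4β-methyl, C20 = 10β-methyl, C17 = methylene carbon on C8); the target SMILES is read as (3R,4S,5R,9S,10R), that is 3α-acetoxy, 4α-CO2H, 5α-H, 9α-H, 10β-CH3.

Step 1
Reactants: 1 geranyl acetate
Product: 2 (2E,6E)-8-hydroxygeranyl acetate
Conditions: SeO2 (cat.), t-BuOOH, salicylic acid (cat.), CH2Cl2, rt
Reagents that add atoms: tert-butyl hydroperoxide, CC(C)(C)OO
Why: Allylic oxidation with SeO2 (ene reaction followed by [2,3]-sigmatropic shift) should pick the (E)-methyl group of the electron-rich terminal alkene, the C2 alkene being deactivated by its allylic acetate.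

Step 2
Reactants: 2 (2E,6E)-8-hydroxygeranyl acetate
Product: 3 (2E)-5-[(2S,3S)-3-(hydroxymethyl)-3-methyloxiran-2-yl]-3-methylpent-2-en-1-yl acetate
Conditions: Ti(OiPr)4 (cat.), L-(+)-diethyl tartrate, t-BuOOH, 4 Å MS, CH2Cl2, −20 °C
Reagents that add atoms: tert-butyl hydroperoxide, CC(C)(C)OO
Why: Sharpless asymmetric epoxidation with the L-(+)-tartrate ligand should deliver oxygen to the face of the (E)-2-methyl allylic alcohol that gives the (2S,3S)-oxirane (the future C3 and C4), while the other alkene lacks a free hydroxyl and stays untouched.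

Step 3
Reactants: 3 epoxy alcohol
Product: 4 (2E)-5-[(2S,3S)-3-(tert-butyldimethylsilyloxymethyl)-3-methyloxiran-2-yl]-3-methylpent-2-en-1-yl acetate
Conditions: TBSCl, imidazole, DMF, 0 °C to rt
Reagents that add atoms: tert-butyldimethylsilyl chloride, CC(C)(C)[Si](C)(C)Cl
Why: Imidazole-mediated silylation of the primary alcohol is mild enough to avoid Payne rearrangement and installs the ether that C18 carries through the cyclization.

Step 4
Reactants: 4 TBS ether acetate
Product: 5 (2E)-5-[(2S,3S)-3-(tert-butyldimethylsilyloxymethyl)-3-methyloxiran-2-yl]-3-methylpent-2-en-1-ol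
Conditions: K2CO3, MeOH, 0 °C
Reagents that add atoms: none
Why: Base-catalysed transesterification should remove the acetate without opening the trisubstituted oxirane or cleaving the primary TBS ether.

Step 5
Reactants: 5 allylic alcohol
Product: 6 (2E)-5-[(2S,3S)-3-(tert-butyldimethylsilyloxymethyl)-3-methyloxiran-2-yl]-3-methylpent-2-enal
Conditions: MnO2, CH2Cl2, rt
Reagents that add atoms: none
Why: MnO2 oxidizes only the allylic alcohol and should keep the (E)-geometry of the future C5=C10 alkene, the oxirane and silyl ether being inert.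

Step 6
Reactants: 6 enal; 7 methyltriphenylphosphonium bromide
Product: 9 epoxy diene tert-butyldimethyl{[(2S,3S)-2-methyl-3-[(3E)-3-methylhexa-3,5-dien-1-yl]oxiran-2-yl]methoxy}silane, via methylenetriphenylphosphorane 8 (not isolated)
Conditions: KN(SiMe3)2, THF, 0 °C; then 6, −78 °C to 0 °C
Reagents that add atoms: none
Why: Wittig methylenation with the salt-free non-stabilized ylide adds C7 as a terminal vinyl group without creating a stereo element and without attacking the oxirane.

Step 7
Reactants: 10 geraniol
Product: 11 geranyl tert-butyldiphenylsilyl ether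
Conditions: TBDPSCl, imidazole, DMF, rt
Reagents that add atoms: tert-butyldiphenylsilyl chloride, CC(C)(C)[Si](Cl)(c1ccccc1)c1ccccc1
Why: Standard silylation gives the C15 ether, chosen because a TBDPS group should survive the Lewis acid of the key step and the later acidic removal of the C18 TBS group.

Step 8
Reactants: 11 geranyl TBDPS ether
Product: 12 6,7-epoxygeranyl tert-butyldiphenylsilyl ether (racemic at the oxirane CH)
Conditions: mCPBA, CH2Cl2, −20 °C to 0 °C
Reagents that add atoms: 3-chloroperoxybenzoic acid, OOC(=O)c1cccc(Cl)c1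
Why: Prilezhaev epoxidation should prefer the more electron-rich 6,7-alkene over the 2,3-alkene that bears the inductively withdrawing allylic silyloxy group, and the oxirane configuration is irrelevant because this carbon is cleaved next.

Step 9
Reactants: 12 6,7-epoxide
Product: 13 (4E)-6-(tert-butyldiphenylsilyloxy)-4-methylhex-4-enal
Conditions: H5IO6, THF/H2O, 0 °C
Reagents that add atoms: none
Why: Periodic acid hydrolyses the oxirane to the glycol and cleaves it (Malaprade-type glycol cleavage) to the aldehyde and acetone, leaving the (E)-alkene and the TBDPS ether intact.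

Step 10
Reactants: 13 aldehyde; 14 carbon tetrabromide
Product: 16 tert-butyl{[(2E)-7,7-dibromo-3-methylhepta-2,6-dien-1-yl]oxy}diphenylsilane, via (dibromomethylene)triphenylphosphorane 15 (not isolated)
Conditions: PPh3, Et3N, CH2Cl2, 0 °C
Reagents that add atoms: none
Why: Ramirez dibromo-olefination (first stage of the Corey–Fuchs sequence) converts the aldehyde into the 1,1-dibromoalkene that supplies C8, with Et3N keeping the medium non-acidic for the silyl ether.

Step 11
Reactants: 9 epoxy diene; 16 1,1-dibromoalkene
Product: 18 (2E,6Z,10E)-7-bromo epoxy triene bis-silyl ether (labdane C8 bromide; C7 trans to C11), via homoallylic B-alkyl-9-BBN 17 (not isolated)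
Conditions: 9-BBN, THF, 0 °C to rt; then 16, PdCl2(dppf) (cat.), AsPh3, aq. Cs2CO3, DMF, rt
Reagents that add atoms: none
Why: Anti-Markovnikov hydroboration of the terminal vinyl group by 9-BBN puts boron on C7 without touching the trisubstituted alkene or the oxirane, and the B-alkyl Suzuki–Miyaura coupling should then occur at the C–Br bond trans to C11, where oxidative addition is faster, giving the (Z)-bromoalkene with C7 trans to C11.

Step 12
Reactants: 18 (Z)-bromoalkene; 19 (trimethylsilyl)methylmagnesium chloride
Product: 21 (2E,6Z,10E)-7-[(trimethylsilyl)methyl] epoxy triene bis-silyl ether (allylsilane; C17 cis to C11), via (trimethylsilyl)methylzinc chloride 20 (not isolated)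
Conditions: ZnCl2, THF, 0 °C; then 18, Pd(P(t-Bu)3)2 (cat.), THF, rt to 40 °C
Reagents that add atoms: none
Why: Negishi coupling replaces the remaining alkenyl bromide by the silylmethyl group with retention of geometry under Pd(P(t-Bu)3)2, a catalyst suited to the second substitution of such 2-bromoalkenes, and the zinc reagent is too mild to open the oxirane.

Step 13
Reactants: 21 epoxy allylsilane
Product: 22 18-(tert-butyldimethylsilyloxy)-15-(tert-butyldiphenylsilyloxy)labda-8(17),13E-dien-3β-ol
Conditions: MeAlCl2, CH2Cl2, −78 °C; then Et3N, aq. MeOH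
Reagents that add atoms: none
Why: MeAlCl2 binds the oxirane oxygen, the C4–O bond ionizes under backside attack by C5 of the (E)-C5=C10 alkene, the C10 cation is taken by C9 of the C8=C9 allylsilane, and the β-silyl cation at C8 sheds Me3Si to leave the C8=C17 methylene, the aluminium alkoxide at C3 giving the 3β-alcohol on work-up. The closest known reaction type is the Lewis acid-promoted, epoxide-initiated cation–olefin polycyclization terminated by a 2-substituted allylsilane. Ring A (C4–C5 bond) should close 6-endo at both the oxirane and the C5=C10 alkene through a chair, and ring B (C10–C9 bond) 6-endo-trig on the allylsilane through a second chair. C3 keeps the oxygen configuration of the Sharpless oxirane and ends equatorial (3β), C4 is inverted so that the CH2OTBS group trans to the chain on the oxirane becomes the equatorial 4α substituent (C18) and the methyl the axial C19, C5 and C10 follow from anti addition across the (E)-C5=C10 alkene (5α-H, 10β-CH3), and C9 follows from the C8=C9 geometry with C7 trans to C11, which places the side chain equatorial (9α-H). The step needs ionization at the tertiary C4 in preference to hydride shift or attack at C3, all-chair folding, and termination only at C8; the substitution pattern of the oxirane, the defined alkene geometries and the β-silicon effect of the C17 silyl group should secure these, and the C13=C14 alkene is deactivated by its allylic silyloxy group and outrun by desilylation.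

Step 14
Reactants: 22 3β-alcohol
Product: 23 18-(tert-butyldimethylsilyloxy)-15-(tert-butyldiphenylsilyloxy)labda-8(17),13E-dien-3-one
Conditions: Dess–Martin periodinane, NaHCO3, CH2Cl2, rt
Reagents that add atoms: none
Why: Dess–Martin oxidation under buffered conditions gives the ketone, which cannot enolize toward the quaternary C4 and has no pathway for β-elimination of the silyloxy group.

Step 15
Reactants: 23 3-ketone
Product: 24 18-(tert-butyldimethylsilyloxy)-15-(tert-butyldiphenylsilyloxy)labda-8(17),13E-dien-3α-ol
Conditions: LiBH(s-Bu)3, THF, −78 °C; then H2O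
Reagents that add atoms: none
Why: Stereoselective ketone reduction with a bulky trialkylborohydride should proceed by equatorial approach, since the axial path past the axial hydrogens on C1 and C5 is blocked for so large a reagent, which sets C3 as the axial 3α-alcohol.

Step 16
Reactants: 24 3α-alcohol
Product: 25 3α-acetoxy-18-(tert-butyldimethylsilyloxy)-15-(tert-butyldiphenylsilyloxy)labda-8(17),13E-diene
Conditions: Ac2O, DMAP, Et3N, CH2Cl2, rt
Reagents that add atoms: acetic anhydride, CC(=O)OC(C)=O
Why: DMAP-catalysed acylation should esterify the hindered axial alcohol, which is the only free hydroxyl present.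

Step 17
Reactants: 25 3α-acetate
Product: 26 3α-acetoxy-15-(tert-butyldiphenylsilyloxy)labda-8(17),13E-dien-18-ol
Conditions: HF·pyridine, pyridine, THF, 0 °C
Reagents that add atoms: none
Why: Acid-type fluoride desilylation removes a primary TBS ether much faster than a TBDPS ether, and the acidic medium disfavours acetyl transfer from O3 to the freed O18.

Step 18
Reactants: 26 C18 alcohol
Product: 27 3α-acetoxy-15-(tert-butyldiphenylsilyloxy)labda-8(17),13E-dien-18-al
Conditions: Dess–Martin periodinane, NaHCO3, CH2Cl2, 0 °C to rt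
Reagents that add atoms: none
Why: Dess–Martin oxidation stops at the aldehyde, which has no α-hydrogen and so cannot epimerize, and taking 26 on at once pre-empts acetyl migration.

Step 19
Reactants: 27 C18 aldehyde
Product: 28 3α-acetoxy-15-(tert-butyldiphenylsilyloxy)labda-8(17),13E-dien-18-oic acid
Conditions: NaClO2, NaH2PO4, 2-methyl-2-butene, t-BuOH/H2O, rt
Reagents that add atoms: sodium chlorite, [Na+].[O-]Cl=O
Why: Pinnick oxidation converts the hindered aldehyde into the acid under weakly acidic conditions, with 2-methyl-2-butene scavenging HOCl so that both alkenes are spared.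

Step 20
Reactants: 28 C18 acid
Product: 29 3α-acetoxy-15-hydroxylabda-8(17),13E-dien-18-oic acid (target)
Conditions: HF·pyridine (excess), THF, 0 °C to rt
Reagents that add atoms: none
Why: Fluoride cleavage of the remaining silyl ether under acidic conditions should leave the secondary acetate, the carboxylic acid and both alkenes untouched and release the target.

Compound list
1 | geranyl acetate | CC(C)=CCC/C(C)=C/COC(C)=O | starting material
2 | (2E,6E)-8-hydroxy-3,7-dimethylocta-2,6-dien-1-yl acetate | OC/C(C)=C/CC/C(C)=C/COC(C)=O | intermediate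
3 | (2E)-5-[(2S,3S)-3-(hydroxymethyl)-3-methyloxiran-2-yl]-3-methylpent-2-en-1-yl acetate | OC[C@]1(C)O[C@H]1CC/C(C)=C/COC(C)=O | intermediate
4 | (2E)-5-[(2S,3S)-3-(tert-butyldimethylsilyloxymethyl)-3-methyloxiran-2-yl]-3-methylpent-2-en-1-yl acetate | CC(C)(C)[Si](C)(C)OC[C@]1(C)O[C@H]1CC/C(C)=C/COC(C)=O | intermediate
5 | (2E)-5-[(2S,3S)-3-(tert-butyldimethylsilyloxymethyl)-3-methyloxiran-2-yl]-3-methylpent-2-en-1-ol | CC(C)(C)[Si](C)(C)OC[C@]1(C)O[C@H]1CC/C(C)=C/CO | intermediate
6 | (2E)-5-[(2S,3S)-3-(tert-butyldimethylsilyloxymethyl)-3-methyloxiran-2-yl]-3-methylpent-2-enal | CC(C)(C)[Si](C)(C)OC[C@]1(C)O[C@H]1CC/C(C)=C/C=O | intermediate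
7 | methyltriphenylphosphonium bromide | C[P+](c1ccccc1)(c1ccccc1)c1ccccc1.[Br-] | starting material
8 | methylenetriphenylphosphorane (not isolated) | C=P(c1ccccc1)(c1ccccc1)c1ccccc1 | intermediate
9 | tert-butyldimethyl{[(2S,3S)-2-methyl-3-[(3E)-3-methylhexa-3,5-dien-1-yl]oxiran-2-yl]methoxy}silane | CC(C)(C)[Si](C)(C)OC[C@]1(C)O[C@H]1CC/C(C)=C/C=C | intermediate
10 | geraniol | CC(C)=CCC/C(C)=C/CO | starting material
11 | geranyl tert-butyldiphenylsilyl ether | CC(C)=CCC/C(C)=C/CO[Si](c1ccccc1)(c1ccccc1)C(C)(C)C | intermediate
12 | (2E)-6,7-epoxy-3,7-dimethyloct-2-en-1-yl tert-butyldiphenylsilyl ether, racemic at the oxirane | CC1(C)OC1CC/C(C)=C/CO[Si](c1ccccc1)(c1ccccc1)C(C)(C)C | intermediate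
13 | (4E)-6-(tert-butyldiphenylsilyloxy)-4-methylhex-4-enal | O=CCC/C(C)=C/CO[Si](c1ccccc1)(c1ccccc1)C(C)(C)C | intermediate
14 | carbon tetrabromide | BrC(Br)(Br)Br | starting material
15 | (dibromomethylene)triphenylphosphorane (not isolated) | BrC(Br)=P(c1ccccc1)(c1ccccc1)c1ccccc1 | intermediate
16 | tert-butyl{[(2E)-7,7-dibromo-3-methylhepta-2,6-dien-1-yl]oxy}diphenylsilane | BrC(Br)=CCC/C(C)=C/CO[Si](c1ccccc1)(c1ccccc1)C(C)(C)C | intermediate
17 | 9-{(3E)-6-[(2S,3S)-3-(tert-butyldimethylsilyloxymethyl)-3-methyloxiran-2-yl]-4-methylhex-3-en-1-yl}-9-borabicyclo[3.3.1]nonane (not isolated) | CC(C)(C)[Si](C)(C)OC[C@]1(C)O[C@H]1CC/C(C)=C/CCB1C2CCCC1CCC2 | intermediate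
18 | (2E,6Z,10E,14S,15S)-7-bromo-16-(tert-butyldimethylsilyloxy)-1-(tert-butyldiphenylsilyloxy)-14,15-epoxy-3,11,15-trimethylhexadeca-2,6,10-triene | CC(C)(C)[Si](C)(C)OC[C@]1(C)O[C@H]1CC/C(C)=C/CC/C(Br)=C/CC/C(C)=C/CO[Si](c1ccccc1)(c1ccccc1)C(C)(C)C | intermediate
19 | (trimethylsilyl)methylmagnesium chloride | C[Si](C)(C)C[Mg]Cl | starting material
20 | (trimethylsilyl)methylzinc chloride (not isolated) | C[Si](C)(C)C[Zn]Cl | intermediate
21 | (2E,6Z,10E,14S,15S)-16-(tert-butyldimethylsilyloxy)-1-(tert-butyldiphenylsilyloxy)-14,15-epoxy-3,11,15-trimethyl-7-[(trimethylsilyl)methyl]hexadeca-2,6,10-triene | CC(C)(C)[Si](C)(C)OC[C@]1(C)O[C@H]1CC/C(C)=C/CC/C(C[Si](C)(C)C)=C/CC/C(C)=C/CO[Si](c1ccccc1)(c1ccccc1)C(C)(C)C | intermediate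
22 | 18-(tert-butyldimethylsilyloxy)-15-(tert-butyldiphenylsilyloxy)labda-8(17),13E-dien-3β-ol (5α-H, 9α-H, 10β-CH3) | C=C1CC[C@@H]2[C@](C)(CC[C@H](O)[C@@]2(C)CO[Si](C)(C)C(C)(C)C)[C@H]1CC/C(C)=C/CO[Si](c1ccccc1)(c1ccccc1)C(C)(C)C | intermediate
23 | 18-(tert-butyldimethylsilyloxy)-15-(tert-butyldiphenylsilyloxy)labda-8(17),13E-dien-3-one | C=C1CC[C@@H]2[C@](C)(CCC(=O)[C@@]2(C)CO[Si](C)(C)C(C)(C)C)[C@H]1CC/C(C)=C/CO[Si](c1ccccc1)(c1ccccc1)C(C)(C)C | intermediate
24 | 18-(tert-butyldimethylsilyloxy)-15-(tert-butyldiphenylsilyloxy)labda-8(17),13E-dien-3α-ol | C=C1CC[C@@H]2[C@](C)(CC[C@@H](O)[C@@]2(C)CO[Si](C)(C)C(C)(C)C)[C@H]1CC/C(C)=C/CO[Si](c1ccccc1)(c1ccccc1)C(C)(C)C | intermediate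
25 | 3α-acetoxy-18-(tert-butyldimethylsilyloxy)-15-(tert-butyldiphenylsilyloxy)labda-8(17),13E-diene | C=C1CC[C@@H]2[C@](C)(CC[C@@H](OC(C)=O)[C@@]2(C)CO[Si](C)(C)C(C)(C)C)[C@H]1CC/C(C)=C/CO[Si](c1ccccc1)(c1ccccc1)C(C)(C)C | intermediate
26 | 3α-acetoxy-15-(tert-butyldiphenylsilyloxy)labda-8(17),13E-dien-18-ol | C=C1CC[C@@H]2[C@](C)(CC[C@@H](OC(C)=O)[C@@]2(C)CO)[C@H]1CC/C(C)=C/CO[Si](c1ccccc1)(c1ccccc1)C(C)(C)C | intermediate
27 | 3α-acetoxy-15-(tert-butyldiphenylsilyloxy)labda-8(17),13E-dien-18-al | C=C1CC[C@@H]2[C@](C)(CC[C@@H](OC(C)=O)[C@@]2(C)C=O)[C@H]1CC/C(C)=C/CO[Si](c1ccccc1)(c1ccccc1)C(C)(C)C | intermediate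
28 | 3α-acetoxy-15-(tert-butyldiphenylsilyloxy)labda-8(17),13E-dien-18-oic acid | C=C1CC[C@@H]2[C@](C)(CC[C@@H](OC(C)=O)[C@@]2(C)C(=O)O)[C@H]1CC/C(C)=C/CO[Si](c1ccccc1)(c1ccccc1)C(C)(C)C | intermediate
29 | (3R,4S,5R,9S,10R)-3-acetoxy-15-hydroxylabda-8(17),13E-dien-18-oic acid | C=C1CC[C@@H]2[C@](C)(CC[C@@H](OC(C)=O)[C@@]2(C)C(=O)O)[C@H]1CC/C(C)=C/CO | target

Total step count: 20. Longest linear sequence: 16 steps (steps 1 to 6, then 11 to 20); the side-chain branch (steps 7 to 10) joins at step 11.

Steps most likely to fail

Step 13. The aluminium-bound oxirane may collapse by hydride shift from C3 to a ketone, or the cascade may stop after ring A, because the silyloxymethyl group slows C4–O ionization; Lewis-acid loss of a silyl ether is a further drain. The fallback changes the mode of ring closure from cationic to radical. It sets out from bromoalkene 18: Negishi coupling with MeZnCl under Pd(P(t-Bu)3)2 should give the all-(E) C8-methyl epoxy triene F1. Cp2TiCl (trivalent titanium, made in the flask from Cp2TiCl2 and Mn dust in THF at rt) then opens the oxirane homolytically to the tertiary C4 radical, which closes ring A and ring B by two 6-endo additions. The C8 radical is captured by a second Cp2TiCl and loses a hydrogen from C17 to give the exocyclic methylene, which returns to the route at 22. In this mode C4 is set by chair folding with the larger CH2OTBS group equatorial and not by inversion, so the C4 epimer may form alongside and would have to be removed by chromatography.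

Step 11. A second oxidative addition into the remaining C–Br bond (double alkylation), erosion of the trans selectivity, and β-hydride loss from the alkylpalladium species may all lower the supply of the (Z)-bromoalkene. The fallback moves the selectivity from the catalyst to the substrate by giving up the dibromide. It sets out from aldehyde 13: olefination with PPh3 and CCl4 in MeCN should give the 1,1-dichloroalkene F2. Borane 17, made from 9 as in step 11, is coupled with F2 under Pd2(dba)3/XantPhos with K3PO4 in THF at reflux; the second C–Cl bond is inert to this catalyst, so the (Z)-chloroalkene F3 with C7 trans to C11 should form without over-alkylation. F3 is then coupled with zinc reagent 20 under Pd(P(t-Bu)3)2 at 60 °C, which returns to the route at 21.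

Step 17. Discrimination between the hindered neopentyl C18 TBS ether and the unhindered allylic TBDPS ether may be incomplete, and acetyl transfer from O3 to O18 may set in once the C18 hydroxyl is free. The fallback moves the selectivity from deprotection, where sterics work against it, to protection, where they work for it. It sets out from 25: both silyl ethers are removed with Bu4NF buffered with AcOH in THF to give the 3α-acetoxy-15,18-diol F4. Only the unhindered allylic C15 hydroxyl is then re-silylated (TBDPSCl, imidazole, CH2Cl2, −20 °C), the neopentyl C18 hydroxyl reacting far more slowly, which returns to the route at 26.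

Further compounds
F1 | step 13 | (2E,6E,10E,14S,15S)-16-(tert-butyldimethylsilyloxy)-1-(tert-butyldiphenylsilyloxy)-14,15-epoxy-3,7,11,15-tetramethylhexadeca-2,6,10-triene | CC(C)(C)[Si](C)(C)OC[C@]1(C)O[C@H]1CC/C(C)=C/CC/C(C)=C/CC/C(C)=C/CO[Si](c1ccccc1)(c1ccccc1)C(C)(C)C
F2 | step 11 | tert-butyl{[(2E)-7,7-dichloro-3-methylhepta-2,6-dien-1-yl]oxy}diphenylsilane | ClC(Cl)=CCC/C(C)=C/CO[Si](c1ccccc1)(c1ccccc1)C(C)(C)C
F3 | step 11 | (2E,6Z,10E,14S,15S)-16-(tert-butyldimethylsilyloxy)-1-(tert-butyldiphenylsilyloxy)-7-chloro-14,15-epoxy-3,11,15-trimethylhexadeca-2,6,10-triene | CC(C)(C)[Si](C)(C)OC[C@]1(C)O[C@H]1CC/C(C)=C/CC/C(Cl)=C/CC/C(C)=C/CO[Si](c1ccccc1)(c1ccccc1)C(C)(C)C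
F4 | step 17 | 3α-acetoxylabda-8(17),13E-diene-15,18-diol | C=C1CC[C@@H]2[C@](C)(CC[C@@H](OC(C)=O)[C@@]2(C)CO)[C@H]1CC/C(C)=C/CO
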